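A direct plan would start from (+)-sclareolide A1 and would excise C-12 (MeLi, Baeyer–Villiger, methanolysis, iodination) to reach 11-iododriman-8α-ol A2.
A2 would be joined to methyl 4-acetoxy-3-iodobenzoate A3 by Ni-catalysed cross-electrophile coupling to give the 11-aryldriman-8α-ol A4.
BF3·OEt2 would then turn A4 into the 4,9-friedodrimane aryl acetate A5 by four 1,2-shifts, and methanolysis would free the phenol.
Weakest would be the cationic rearrangement: each cation on the way could lose a proton early, and the last one would favour the Δ3 alkene, to which the 4(11)-alkene would also drift in acid.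
Next would be the cross-electrophile coupling: the CH2I group would hang on a methine flanked by two fully substituted carbons and, as a 1,3-iodohydrin, would be open to oxetane formation, fragmentation and reduction.
Last, the four-step excision of one carbon would add length without adding complexity.

**New strategy.** The decalin is read backwards: C-9 becomes the initiating carbon of a radical polyene cyclisation and the C-4 methylene its terminus. An acyclic α-bromo aryl ketone, which already holds the arene, all fifteen terpenoid carbons and one catalyst-set stereocentre (C-8), gives the C-9 radical. This closes ring B (C9–C10, 6-endo) and then ring A (C5–C4, 6-exo-dig on a terminal alkyne). The step exploits the contiguous C8–C9–C10–C5 array and the C-4 methylene next to quaternary C-5. One operation sets C-9, C-10 and C-5 and fixes the 4(11)-alkene, so no cation cascade, no hindered sp3 coupling and no carbon excision remain.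

Key step: step 10

Numbering: 4,9-friedodrimane numbering is used throughout. C-11 is the exocyclic CH2 on C-4, C-12/13/14 are the methyls on C-5/8/9, and C-15 is the benzylic carbon.
Assumption: (5-chloropent-1-yn-1-yl)trimethylsilane and 1-methylcyclopropane-1-carbaldehyde are taken as commercial.
Remark: C-9 is carried as both epimers from step 5 to step 9, because it becomes a planar radical in step 10.

## Route

Step 1
Reactants: 1 (5-chloropent-1-yn-1-yl)trimethylsilane; 2 1-methylcyclopropane-1-carbaldehyde
Product: 4 (±)-1-(1-methylcyclopropyl)-6-(trimethylsilyl)hex-5-yn-1-ol, via [5-(trimethylsilyl)pent-4-yn-1-yl]magnesium chloride 3 (not isolated)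
Conditions: Mg, THF, reflux; then 2, 0 °C; aq. NH4Cl
Reagents that add atoms: none
Why: Grignard addition to an aldehyde joins C-1 to C-10; the carbinol centre is racemic and is destroyed in step 2.

Step 2
Reactants: 4 (±)-1-(1-methylcyclopropyl)-6-(trimethylsilyl)hex-5-yn-1-ol
Product: 6 (E)-(9-bromo-7-methylnon-6-en-1-yn-1-yl)trimethylsilane, via [6-bromo-6-(1-methylcyclopropyl)hex-1-yn-1-yl]trimethylsilane 5 (not isolated)
Conditions: PBr3, LiBr, 2,4,6-collidine, Et2O, −30 → 0 °C; then ZnBr2, Et2O, 0 °C
Reagents that add atoms: PBr3, BrP(Br)Br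
Why: Julia–Johnson cyclopropylcarbinyl-to-homoallyl rearrangement, in which bromide opens the ZnBr2-activated ring through the bisected conformer that turns the C-1 chain away from the two ring methylenes and toward the smaller methyl group, which should give the E trisubstituted alkene (C-1 trans to C-6).

Step 3
Reactants: 7 (E)-but-2-enoyl chloride
Product: 8 S-ethyl (E)-but-2-enethioate
Conditions: EtSH, Et3N, CH2Cl2, 0 °C
Reagents that add atoms: ethanethiol, CCS
Why: S-acylation (nucleophilic acyl substitution) that keeps the alkene geometry.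

Step 4
Reactants: 6 (E)-(9-bromo-7-methylnon-6-en-1-yn-1-yl)trimethylsilane; 8 S-ethyl (E)-but-2-enethioate
Product: 10 S-ethyl (3S,6E)-3,6-dimethyl-12-(trimethylsilyl)dodec-6-en-11-ynethioate, via (E)-[3-methyl-9-(trimethylsilyl)non-3-en-8-yn-1-yl]magnesium bromide 9 (not isolated)
Conditions: Mg, Et2O; then 8, CuI (cat.), Tol-BINAP (cat., the enantiomer that delivers the alkyl group to the Re face of C-β), t-BuOMe, −70 °C
Reagents that add atoms: none
Why: Copper-catalysed asymmetric conjugate addition of a Grignard reagent to an α,β-unsaturated thioester forms C7–C8 and sets C-8 as S through the chiral ligand.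

Step 5
Reactants: 10 S-ethyl (3S,6E)-3,6-dimethyl-12-(trimethylsilyl)dodec-6-en-11-ynethioate
Product: 12 S-ethyl (3S,6E)-2,3,6-trimethyl-12-(trimethylsilyl)dodec-6-en-11-ynethioate (both C-2 epimers), via lithium (3S,6E)-1-(ethylsulfanyl)-3,6-dimethyl-12-(trimethylsilyl)dodeca-1,6-dien-11-yn-1-olate 11 (not isolated)
Conditions: LDA, THF, −78 °C; then MeI, DMPU, −78 → −40 °C
Reagents that add atoms: iodomethane, CI
Why: Thioester enolate alkylation (SN2 on MeI) installs C-14, and the epimer mixture at C-9 is harmless because that centre is planarised in step 10.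

Step 6
Reactants: 13 methyl 4-hydroxy-3-iodobenzoate
Product: 14 methyl 4-[(ethoxycarbonyl)oxy]-3-iodobenzoate
Conditions: ClCO2Et, Et3N, CH2Cl2, 0 °C
Reagents that add atoms: ethyl chloroformate, CCOC(=O)Cl
Why: O-acylation of the phenol gives a carbonate that is inert to zinc, palladium and radicals and later serves as the leaving group that removes the C-15 oxygen.

Step 7
Reactants: 14 methyl 4-[(ethoxycarbonyl)oxy]-3-iodobenzoate; 12 S-ethyl (3S,6E)-2,3,6-trimethyl-12-(trimethylsilyl)dodec-6-en-11-ynethioate
Product: 16 methyl 4-[(ethoxycarbonyl)oxy]-3-[(3S,6E)-2,3,6-trimethyl-12-(trimethylsilyl)dodec-6-en-11-ynoyl]benzoate (C-2 epimers), via {2-[(ethoxycarbonyl)oxy]-5-(methoxycarbonyl)phenyl}zinc iodide 15 (not isolated)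
Conditions: Zn, LiCl, THF, rt; then 12, PdCl2(PPh3)2 (cat.), THF/toluene, rt → 40 °C
Reagents that add atoms: none
Why: LiCl-assisted zinc insertion followed by Fukuyama coupling (Pd-catalysed acylation of an organozinc by a thioester) forms the aryl–C15 bond, stops at the ketone, tolerates the ester, the carbonate and the silylalkyne, and leaves C-8 untouched.

Step 8
Reactants: 16 methyl 4-[(ethoxycarbonyl)oxy]-3-[(3S,6E)-2,3,6-trimethyl-12-(trimethylsilyl)dodec-6-en-11-ynoyl]benzoate
Product: 17 methyl 4-[(ethoxycarbonyl)oxy]-3-[(3S,6E)-2,3,6-trimethyldodec-6-en-11-ynoyl]benzoate (C-2 epimers)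
Conditions: AgNO3 (cat.), acetone/H2O, rt
Reagents that add atoms: none
Why: Silver-catalysed protiodesilylation of an alkynylsilane runs under neutral conditions that spare the aryl carbonate and the ester.

Step 9
Reactants: 17 methyl 4-[(ethoxycarbonyl)oxy]-3-[(3S,6E)-2,3,6-trimethyldodec-6-en-11-ynoyl]benzoate
Product: 19 methyl 3-[(3S,6E)-2-bromo-2,3,6-trimethyldodec-6-en-11-ynoyl]-4-[(ethoxycarbonyl)oxy]benzoate (C-2 epimers), via methyl 4-[(ethoxycarbonyl)oxy]-3-{(3S,6E)-2,3,6-trimethyl-1-[(trimethylsilyl)oxy]dodeca-1,6-dien-11-yn-1-yl}benzoate 18 (not isolated)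
Conditions: TMSOTf, Et3N, CH2Cl2, 0 °C → rt; then NBS, THF, −78 → 0 °C
Reagents that add atoms: N-bromosuccinimide, O=C1CCC(=O)N1Br; TMSOTf, C[Si](C)(C)OS(=O)(=O)C(F)(F)F (silicon only in 18)
Why: Soft enolisation and electrophilic bromination of the silyl enol ether, which outcompetes the trisubstituted alkene and the alkyne for NBS, and since no free enolate forms the carbonate cannot migrate.

Step 10
Reactants: 19 methyl 3-[(3S,6E)-2-bromo-2,3,6-trimethyldodec-6-en-11-ynoyl]-4-[(ethoxycarbonyl)oxy]benzoate
Product: 20 methyl 4-[(ethoxycarbonyl)oxy]-3-{[(1R,2S,4aS,8aR)-1,2,4a-trimethyl-5-methylidenedecahydronaphthalen-1-yl]carbonyl}benzoate (15-oxodictyoceratin C ethyl carbonate; trans-decalin, 5β,8β,9β-methyl, 10α-H)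
Conditions: (TMS)3SiH (1.2 equiv, syringe pump), AIBN (cat.), benzene (5 mM), 80 °C
Reagents that add atoms: none
Why: Bromine abstraction by the silyl radical gives the planar, electrophilic C-9 α-keto radical, which adds 6-endo-trig to C-10 of the electron-rich trisubstituted alkene (ring B; 5-exo attack at C-5 would join two fully substituted carbons), the resulting nucleophilic tertiary C-5 radical closes ring A 6-exo-dig on C-4 of the terminal alkyne, and the vinyl radical takes hydrogen from the silane and carries the chain. The closest known reaction type is the reductive tandem radical cyclisation of halo-enynes that ends on a terminal alkyne, combined with the 6-endo polyene cyclisations of α-carbonyl radicals. C-9 is controlled by C-8 through allylic 1,3-strain in the conjugated radical: C8–H eclipses the C9–C15 bond, so the chair places C-13 and the aroyl group equatorial and C-14 axial, and the chain can reach one face only. C-10 follows from the chair transition state and the E alkene (C-1 equatorial, H-10 axial and anti to C-14). C-5 is set in the second closure, where only the trans mode keeps C-6 and C-9 equatorial on the nascent ring A, and the equatorial aroyl group cannot reach the C-5 radical. The step needs cyclisation to outrun hydrogen transfer, which high dilution, slow addition and the slow donor (TMS)3SiH should secure, and the alkene position is fixed because it comes from the alkyne, C-5 is quaternary and no acid is present.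

Step 11
Reactants: 20 15-oxodictyoceratin C ethyl carbonate
Product: 22 dictyoceratin C (methyl 4-hydroxy-3-{[(1R,2S,4aS,8aS)-1,2,4a-trimethyl-5-methylidenedecahydronaphthalen-1-yl]methyl}benzoate), via the o-quinone methide of dictyoceratin C (C15=C3′ and C4′=O, decalin unchanged) 21 (not isolated)
Conditions: NaBH4 (excess), THF/H2O, 0 °C → rt
Reagents that add atoms: none
Why: Borohydride reduction of an o-(alkoxycarbonyloxy)aryl ketone to the o-alkylphenol, in which hydride adds to C-15, the ethoxycarbonyl group moves to the new alkoxide and leaves to give 21, and a second hydride adds 1,4 at C-15, all under basic conditions that leave the 4(11)-alkene, the methyl ester and the four stereocentres untouched.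

## Compound list

1 | (5-chloropent-1-yn-1-yl)trimethylsilane | C[Si](C)(C)C#CCCCCl | starting material
2 | 1-methylcyclopropane-1-carbaldehyde | CC1(C=O)CC1 | starting material
3 | [5-(trimethylsilyl)pent-4-yn-1-yl]magnesium chloride | C[Si](C)(C)C#CCCC[Mg]Cl | intermediate
4 | (±)-1-(1-methylcyclopropyl)-6-(trimethylsilyl)hex-5-yn-1-ol | CC1(CC1)C(O)CCCC#C[Si](C)(C)C | intermediate
5 | [6-bromo-6-(1-methylcyclopropyl)hex-1-yn-1-yl]trimethylsilane (racemic) | CC1(CC1)C(Br)CCCC#C[Si](C)(C)C | intermediate
6 | (E)-(9-bromo-7-methylnon-6-en-1-yn-1-yl)trimethylsilane | BrCC/C(C)=C/CCCC#C[Si](C)(C)C | intermediate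
7 | (E)-but-2-enoyl chloride | C/C=C/C(=O)Cl | starting material
8 | S-ethyl (E)-but-2-enethioate | C/C=C/C(=O)SCC | intermediate
9 | (E)-[3-methyl-9-(trimethylsilyl)non-3-en-8-yn-1-yl]magnesium bromide | Br[Mg]CC/C(C)=C/CCCC#C[Si](C)(C)C | intermediate
10 | S-ethyl (3S,6E)-3,6-dimethyl-12-(trimethylsilyl)dodec-6-en-11-ynethioate | CCSC(=O)C[C@@H](C)CC/C(C)=C/CCCC#C[Si](C)(C)C | intermediate
11 | lithium (3S,6E)-1-(ethylsulfanyl)-3,6-dimethyl-12-(trimethylsilyl)dodeca-1,6-dien-11-yn-1-olate (enolate geometry open) | [Li+].CCSC([O-])=C[C@@H](C)CC/C(C)=C/CCCC#C[Si](C)(C)C | intermediate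
12 | S-ethyl (3S,6E)-2,3,6-trimethyl-12-(trimethylsilyl)dodec-6-en-11-ynethioate (C-2 epimers) | CCSC(=O)C(C)[C@@H](C)CC/C(C)=C/CCCC#C[Si](C)(C)C | intermediate
13 | methyl 4-hydroxy-3-iodobenzoate | COC(=O)c1ccc(O)c(I)c1 | starting material
14 | methyl 4-[(ethoxycarbonyl)oxy]-3-iodobenzoate | CCOC(=O)Oc1ccc(C(=O)OC)cc1I | intermediate
15 | {2-[(ethoxycarbonyl)oxy]-5-(methoxycarbonyl)phenyl}zinc iodide | CCOC(=O)Oc1ccc(C(=O)OC)cc1[Zn]I | intermediate
16 | methyl 4-[(ethoxycarbonyl)oxy]-3-[(3S,6E)-2,3,6-trimethyl-12-(trimethylsilyl)dodec-6-en-11-ynoyl]benzoate (C-2 epimers) | CCOC(=O)Oc1ccc(C(=O)OC)cc1C(=O)C(C)[C@@H](C)CC/C(C)=C/CCCC#C[Si](C)(C)C | intermediate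
17 | methyl 4-[(ethoxycarbonyl)oxy]-3-[(3S,6E)-2,3,6-trimethyldodec-6-en-11-ynoyl]benzoate (C-2 epimers) | CCOC(=O)Oc1ccc(C(=O)OC)cc1C(=O)C(C)[C@@H](C)CC/C(C)=C/CCCC#C | intermediate
18 | methyl 4-[(ethoxycarbonyl)oxy]-3-{(3S,6E)-2,3,6-trimethyl-1-[(trimethylsilyl)oxy]dodeca-1,6-dien-11-yn-1-yl}benzoate (enol geometry open) | CCOC(=O)Oc1ccc(C(=O)OC)cc1C(O[Si](C)(C)C)=C(C)[C@@H](C)CC/C(C)=C/CCCC#C | intermediate
19 | methyl 3-[(3S,6E)-2-bromo-2,3,6-trimethyldodec-6-en-11-ynoyl]-4-[(ethoxycarbonyl)oxy]benzoate (C-2 epimers) | CCOC(=O)Oc1ccc(C(=O)OC)cc1C(=O)C(C)(Br)[C@@H](C)CC/C(C)=C/CCCC#C | intermediate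
20 | methyl 4-[(ethoxycarbonyl)oxy]-3-{[(1R,2S,4aS,8aR)-1,2,4a-trimethyl-5-methylidenedecahydronaphthalen-1-yl]carbonyl}benzoate | C=C1CCC[C@H]2[C@](C)(C(=O)c3cc(C(=O)OC)ccc3OC(=O)OCC)[C@@H](C)CC[C@]12C | intermediate
21 | o-quinone methide of dictyoceratin C (C15=C3′ and C4′=O, decalin unchanged; geometry at C-15 open) | C=C1CCC[C@H]2[C@](C)(C=C3C=C(C(=O)OC)C=CC3=O)[C@@H](C)CC[C@]12C | intermediate
22 | dictyoceratin C | C=C1CCC[C@H]2[C@](C)(Cc3cc(C(=O)OC)ccc3O)[C@@H](C)CC[C@]12C | target

## Totals and risks

Total steps: 11. Longest linear sequence: 9 (steps 1, 2, 4, 5, 7, 8, 9, 10, 11).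

1. **Step 10 (key step).** Hydrogen transfer from the silane to the C-9 or C-5 radical could outrun ring closure, above all the slower 6-exo-dig closure. The fallback separates cyclisation from reduction and sets out from 19. A copper-catalysed bromine-atom-transfer radical cyclisation (CuBr, tris(2-pyridylmethyl)amine, 1,2-dichloroethane, 80 °C) has no hydrogen donor and re-activates any tertiary bromide formed by early transfer, so it would end at the bicyclic vinyl bromide F1. Palladium-catalysed hydrodebromination (Pd(PPh3)4, Bu3SnH) would then come back to the route at 20.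

2. **Step 11.** Hydride attack on the C-15 ketone, which sits between a quaternary carbon and an ortho-substituted arene, could be slower than hydrolytic loss of the carbonate, which would stall the sequence at an unreactive phenoxide. The fallback replaces hydride addition by electron transfer, which is far less sensitive to steric hindrance, and sets out from 20. K2CO3/MeOH would give 15-oxodictyoceratin C F2, and SmI2/H2O in THF would reduce the ketone through its ketyl to 15-hydroxydictyoceratin C F3. ClCO2Et/Et3N would acylate only the phenol, giving the 15-hydroxy aryl ethyl carbonate F4. NaBH4 in aqueous NaOH/THF would then trigger the carbonate shift and come back to the route at 21 and so at 22.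

3. **Step 7.** Acyl transfer from a thioester that is branched at C-α and C-β to an ortho-substituted arylzinc could stall at transmetalation or reductive elimination. The fallback forms the aryl–C15 bond within one molecule and sets out from 12. LiOH in aqueous THF/MeOH would cleave the thioester and the alkynylsilane, giving (3S,6E)-2,3,6-trimethyldodec-6-en-11-ynoic acid F5, and EDC/DMAP with methyl 4-hydroxybenzoate would give the aryl ester F6. A photo-Fries rearrangement (254 nm, cyclohexane), with the para position blocked, would give the o-hydroxyaryl ketone F7, and ClCO2Et/Et3N would come back to the route at 17.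

## Further compounds

F1 | step 10 | 11-bromo derivative of 20 (vinyl bromide, E/Z open) | BrC=C1CCC[C@H]2[C@](C)(C(=O)c3cc(C(=O)OC)ccc3OC(=O)OCC)[C@@H](C)CC[C@]12C
F2 | step 11 | 15-oxodictyoceratin C | C=C1CCC[C@H]2[C@](C)(C(=O)c3cc(C(=O)OC)ccc3O)[C@@H](C)CC[C@]12C
F3 | step 11 | 15-hydroxydictyoceratin C (C-15 epimers) | C=C1CCC[C@H]2[C@](C)(C(O)c3cc(C(=O)OC)ccc3O)[C@@H](C)CC[C@]12C
F4 | step 11 | 15-hydroxydictyoceratin C 4′-O-ethyl carbonate (C-15 epimers) | C=C1CCC[C@H]2[C@](C)(C(O)c3cc(C(=O)OC)ccc3OC(=O)OCC)[C@@H](C)CC[C@]12C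
F5 | step 7 | (3S,6E)-2,3,6-trimethyldodec-6-en-11-ynoic acid (C-2 epimers) | OC(=O)C(C)[C@@H](C)CC/C(C)=C/CCCC#C
F6 | step 7 | methyl 4-{[(3S,6E)-2,3,6-trimethyldodec-6-en-11-ynoyl]oxy}benzoate (C-2 epimers) | COC(=O)c1ccc(OC(=O)C(C)[C@@H](C)CC/C(C)=C/CCCC#C)cc1
F7 | step 7 | methyl 4-hydroxy-3-[(3S,6E)-2,3,6-trimethyldodec-6-en-11-ynoyl]benzoate (C-2 epimers) | COC(=O)c1ccc(O)c(C(=O)C(C)[C@@H](C)CC/C(C)=C/CCCC#C)c1
A1 | direct plan | (+)-sclareolide | C[C@]12CCCC(C)(C)[C@@H]1CC[C@@]3(C)OC(=O)C[C@H]23
A2 | direct plan | 11-iododriman-8α-ol | C[C@]12CCCC(C)(C)[C@@H]1CC[C@@](C)(O)[C@@H]2CI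
A3 | direct plan | methyl 4-acetoxy-3-iodobenzoate | COC(=O)c1ccc(OC(C)=O)c(I)c1
A4 | direct plan | methyl 4-acetoxy-3-[(8α-hydroxydriman-11-yl)]benzoate | C[C@]12CCCC(C)(C)[C@@H]1CC[C@@](C)(O)[C@@H]2Cc1cc(C(=O)OC)ccc1OC(C)=O
A5 | direct plan | dictyoceratin C O-acetate | C=C1CCC[C@H]2[C@](C)(Cc3cc(C(=O)OC)ccc3OC(C)=O)[C@@H](C)CC[C@]12C
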